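**Retrosynthetic overview**

1. Locants are the bicyclo[3.3.1]nonane ones of the target: C1 (prenyl bridgehead), C2–C3–C4 (acylated β-diketone bridge), C5 (methyl bridgehead), C6H2–C7H–C8Me2, C9 (bridging C=O); ring A = C1–C2–C3–C4–C5–C9, ring B = C1–C8–C7–C6–C5–C9.
2. The last C–C bond made is in the C7 prenyl group, grown from a 7-methylidene group by exo-face hydroboration and sp3–sp2 Suzuki–Miyaura coupling (this sets C7 with the prenyl group endo); the C4 enol is carried as its methyl ether until the last step.
3. Key disconnections are C5–C6 (closure of ring B) together with C1–C8; they unravel the bicycle to a flat, achiral aryl allyl ether in which ring A is a fully substituted phloroglucinol ring (O2 allylated, O4 and O9 methylated).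
4. Enabling feature: C1 and C5 are both α to C9 in ring A, and the C8(Me2)–C7(=CH2)–C6H2 bridge is a 2-methyleneallyl unit; as a 2-(chloromethyl)-3-methylbut-2-enyl group on O2 it can migrate [3,3] only to C1 (C3 carries the acyl group), which makes C1–C8 and leaves C5 as the β-carbon of a C9 enol ether lying over a symmetrical allylic chloride whose terminus is C6.
5. Ring order: ring A is bought as 3,5-dimethoxy-4-methylphenol and dressed by acylation (C3), prenylation (C1) and O-alkylation (O2); ring B is closed in the key step; the bis-electrophile comes from diethyl isopropylidenemalonate.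

Key step: step 6

Assumption: 3,5-dimethoxy-4-methylphenol is treated as a catalogue chemical (otherwise one Dakin oxidation from commercial 3,5-dimethoxy-4-methylbenzaldehyde), and the target is drawn as the C4-enol tautomer given although it will exist as a mixture of enol tautomers.
Assumption: the sense of induction in step 6 cannot be predicted with confidence; t-Bu-box stands for whichever ligand antipode delivers the (6R)-dienone.

**Route**

Step 1
Reactants: 1 diethyl 2-(propan-2-ylidene)propanedioate
Product: 2 2-(propan-2-ylidene)propane-1,3-diol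
Conditions: i-Bu2AlH (4.5 equiv), CH2Cl2, −78 → 0 °C; aq. potassium sodium tartrate
Reagents that add atoms: none
Why: Both ester groups of the alkylidene malonate are reduced to primary allylic alcohols by i-Bu2AlH (ester-to-alcohol hydride reduction), which adds 1,2 to α,β-unsaturated esters at low temperature and so leaves the tetrasubstituted alkene untouched.

Step 2
Reactants: 2 2-(propan-2-ylidene)propane-1,3-diol
Product: 3 1-chloro-2-(chloromethyl)-3-methylbut-2-ene
Conditions: PPh3 (2.4 equiv), CCl4 (3 equiv), MeCN, 0 → 20 °C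
Reagents that add atoms: tetrachloromethane, ClC(Cl)(Cl)Cl
Why: Appel reaction, in which each primary allylic hydroxyl group is displaced by chloride through its oxyphosphonium ion in an SN2 sense, so the tetrasubstituted alkene is not transposed.

Step 3
Reactants: 4 3,5-dimethoxy-4-methylphenol
Product: 5 1-(6-hydroxy-2,4-dimethoxy-3-methylphenyl)-2-methylpropan-1-one
Conditions: i-PrCOCl (1.1 equiv), TiCl4 (1.2 equiv), CH2Cl2, 0 → 20 °C; aq. HCl
Reagents that add atoms: 2-methylpropanoyl chloride, CC(C)C(Cl)=O
Why: Friedel–Crafts acylation of the titanium phenoxide takes place at one of the two equivalent ring C–H positions ortho to the hydroxyl group, and chelation of the product ketone by titanium stops the reaction after one acylation.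

Step 4
Reactants: 5 1-(6-hydroxy-2,4-dimethoxy-3-methylphenyl)-2-methylpropan-1-one
Product: 6 1-[2-hydroxy-4,6-dimethoxy-5-methyl-3-(3-methylbut-2-en-1-yl)phenyl]-2-methylpropan-1-one
Conditions: 2-methylbut-3-en-2-ol (1.5 equiv), BF3·OEt2 (0.5 equiv), 1,4-dioxane, 20 °C
Reagents that add atoms: 2-methylbut-3-en-2-ol, CC(C)(O)C=C
Why: Friedel–Crafts prenylation by the tertiary allylic cation can occur only at the single remaining ring C–H (ortho to OH, para to OMe), and attack through the unhindered primary terminus of the cation gives the linear prenyl group.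

Step 5
Reactants: 6 1-[2-hydroxy-4,6-dimethoxy-5-methyl-3-(3-methylbut-2-en-1-yl)phenyl]-2-methylpropan-1-one, 3 1-chloro-2-(chloromethyl)-3-methylbut-2-ene
Product: 7 1-[2-{[2-(chloromethyl)-3-methylbut-2-en-1-yl]oxy}-4,6-dimethoxy-5-methyl-3-(3-methylbut-2-en-1-yl)phenyl]-2-methylpropan-1-one
Conditions: Cs2CO3 (1.5 equiv), 3 (3 equiv), DMF, 40 °C
Reagents that add atoms: none
Why: Williamson ether synthesis on the only free hydroxyl group, in which the two CH2Cl ends of 3 are equivalent so that a single constitutional ether can form, while the excess of 3 suppresses double O-alkylation.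

Step 6
Reactants: 7 1-[2-{[2-(chloromethyl)-3-methylbut-2-en-1-yl]oxy}-4,6-dimethoxy-5-methyl-3-(3-methylbut-2-en-1-yl)phenyl]-2-methylpropan-1-one
Product: 9 (1R,5R)-4-methoxy-5,8,8-trimethyl-7-methylidene-1-(3-methylbut-2-en-1-yl)-3-(2-methylpropanoyl)bicyclo[3.3.1]non-3-ene-2,9-dione, via (6R)-cyclohexadienone 8 (not isolated)
Conditions: Cu(OTf)2 (10 mol %), t-Bu-box (11 mol %, using the enantiomer that gives (6R)-8), 4 Å MS, CH2Cl2, −20 → 0 °C; then THF, P(OPh)3 (40 mol %), Pd2(dba)3 (5 mol %), 0 → 20 °C, same flask
Reagents that add atoms: none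
Why: Proposed new method: divalent copper chelated by O2 and the isobutyryl oxygen should trigger a charge-accelerated, enantioselective dearomative Claisen rearrangement that moves the allyl group from O2 to C1 (C3 is blocked by the acyl group) and forms the C1–C8 bond with allylic transposition, the closest known reaction type being the copper bis(oxazoline)-catalysed dearomative Claisen rearrangement of allyl 2-naphthyl ethers that carry a chelating carbonyl group next to the ether oxygen. Zerovalent palladium then ionises the allylic chloride of 8 (now on a 1,1-disubstituted alkene, with no β-hydrogen on C8) and C5, the β-carbon of the C9 methyl enol ether, attacks the π-allyl terminus C6 anti to the metal, after which chloride removes the methyl group from the C9 oxocarbenium ion as MeCl; the closest known reaction types are Tsuji–Trost allylations of silyl enol ethers and of electron-rich arenes. The ring closed is ring B (six-membered, C1–C8–C7–C6–C5–C9), formally 6-exo-tet at C6 and degenerate with the SN2′ mode because both allyl termini are CH2 groups. C1 is set by the chiral copper complex, which decides the face of the arene that receives the allyl group, and C5 is set by C1, because the three-carbon tether can reach C5 only on the face syn to C8. The step needs C5 to win over C3 and over the carbonyl oxygens as the nucleophile, which the substrate secures by the two acyl groups that deactivate C3 and by the softness of the π-allyl electrophile, and it needs ring closure to outrun the Cope shift of the allyl unit from C1 to C5, which is why both stages are run at or below 20 °C without isolation of 8.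

Step 7
Reactants: 9 (1R,5R)-4-methoxy-5,8,8-trimethyl-7-methylidene-1-(3-methylbut-2-en-1-yl)-3-(2-methylpropanoyl)bicyclo[3.3.1]non-3-ene-2,9-dione
Product: 11 (1R,5R,7R)-4-methoxy-5,8,8-trimethyl-1,7-bis(3-methylbut-2-en-1-yl)-3-(2-methylpropanoyl)bicyclo[3.3.1]non-3-ene-2,9-dione, via B-alkyl-9-BBN adduct 10 (not isolated)
Conditions: 9-BBN-H (1.3 equiv), THF, 0 → 20 °C; then 1-bromo-2-methylprop-1-ene (2 equiv), PdCl2(dppf) (5 mol %), aq. K3PO4 (3 equiv), DMF, 50 °C
Reagents that add atoms: 1-bromo-2-methylprop-1-ene, CC(C)=CBr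
Why: Hydroboration with 9-BBN-H should select the 1,1-disubstituted exocyclic alkene over the two trisubstituted prenyl alkenes and deliver hydrogen to C7 from the exo face (the endo face is covered by the C2–C3–C4 bridge), which places the CH2–B arm endo, and the B-alkyl Suzuki–Miyaura coupling with the alkenyl bromide then completes the prenyl group without touching C7.

Step 8
Reactants: 11 (1R,5R,7R)-4-methoxy-5,8,8-trimethyl-1,7-bis(3-methylbut-2-en-1-yl)-3-(2-methylpropanoyl)bicyclo[3.3.1]non-3-ene-2,9-dione
Product: 12 (1R,5R,7R)-4-hydroxy-5,8,8-trimethyl-1,7-bis(3-methylbut-2-en-1-yl)-3-(2-methylpropanoyl)bicyclo[3.3.1]non-3-ene-2,9-dione (CNP0265287.1)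
Conditions: LiCl (5 equiv), DMSO, 120 °C; aq. HCl work-up
Reagents that add atoms: none
Why: SN2 O-demethylation of the vinylogous methyl ester by chloride (the dealkylation half of the Krapcho reaction) releases the stabilised β-triketone enolate, which is protonated on work-up, and no stereocentre can epimerise because C1 and C5 are quaternary and C7 is not α to a carbonyl group.

**Compound list**

1 | diethyl 2-(propan-2-ylidene)propanedioate | CCOC(=O)C(=C(C)C)C(=O)OCC | starting material
2 | 2-(propan-2-ylidene)propane-1,3-diol | CC(C)=C(CO)CO | intermediate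
3 | 1-chloro-2-(chloromethyl)-3-methylbut-2-ene | CC(C)=C(CCl)CCl | intermediate
4 | 3,5-dimethoxy-4-methylphenol | COc1cc(O)cc(OC)c1C | starting material
5 | 1-(6-hydroxy-2,4-dimethoxy-3-methylphenyl)-2-methylpropan-1-one | CC(C)C(=O)c1c(O)cc(OC)c(C)c1OC | intermediate
6 | 1-[2-hydroxy-4,6-dimethoxy-5-methyl-3-(3-methylbut-2-en-1-yl)phenyl]-2-methylpropan-1-one | CC(C)C(=O)c1c(O)c(CC=C(C)C)c(OC)c(C)c1OC | intermediate
7 | 1-[2-{[2-(chloromethyl)-3-methylbut-2-en-1-yl]oxy}-4,6-dimethoxy-5-methyl-3-(3-methylbut-2-en-1-yl)phenyl]-2-methylpropan-1-one | CC(C)C(=O)c1c(OCC(CCl)=C(C)C)c(CC=C(C)C)c(OC)c(C)c1OC | intermediate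
8 | (6R)-6-[3-(chloromethyl)-2-methylbut-3-en-2-yl]-3,5-dimethoxy-4-methyl-6-(3-methylbut-2-en-1-yl)-2-(2-methylpropanoyl)cyclohexa-2,4-dien-1-one (not isolated) | CC(C)C(=O)C1=C(OC)C(C)=C(OC)[C@@](CC=C(C)C)(C(C)(C)C(=C)CCl)C1=O | intermediate
9 | (1R,5R)-4-methoxy-5,8,8-trimethyl-7-methylidene-1-(3-methylbut-2-en-1-yl)-3-(2-methylpropanoyl)bicyclo[3.3.1]non-3-ene-2,9-dione | C=C1C[C@@]2(C)C(=O)[C@](CC=C(C)C)(C(=O)C(C(=O)C(C)C)=C2OC)C1(C)C | intermediate
10 | (1R,5R,7R)-7-[(9-borabicyclo[3.3.1]nonan-9-yl)methyl]-4-methoxy-5,8,8-trimethyl-1-(3-methylbut-2-en-1-yl)-3-(2-methylpropanoyl)bicyclo[3.3.1]non-3-ene-2,9-dione (not isolated) | C(B1C2CCCC1CCC2)[C@@H]1C[C@@]2(C)C(=O)[C@](CC=C(C)C)(C(=O)C(C(=O)C(C)C)=C2OC)C1(C)C | intermediate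
11 | (1R,5R,7R)-4-methoxy-5,8,8-trimethyl-1,7-bis(3-methylbut-2-en-1-yl)-3-(2-methylpropanoyl)bicyclo[3.3.1]non-3-ene-2,9-dione | CC(C)=CC[C@@H]1C[C@@]2(C)C(=O)[C@](CC=C(C)C)(C(=O)C(C(=O)C(C)C)=C2OC)C1(C)C | intermediate
12 | (1R,5R,7R)-4-hydroxy-5,8,8-trimethyl-1,7-bis(3-methylbut-2-en-1-yl)-3-(2-methylpropanoyl)bicyclo[3.3.1]non-3-ene-2,9-dione (CNP0265287.1) | CC(C)=CC[C@@H]1C[C@@]2(C)C(=O)[C@](CC=C(C)C)(C(=O)C(C(=O)C(C)C)=C2O)C1(C)C | target

**Summary**

Total step count: 8.
Longest linear sequence: 6 steps (steps 3–8 from phenol 4; equally steps 1, 2, 5, 6, 7, 8 from malonate 1).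

**Three steps most likely to fail**

1. Step 6 (proposed new method). Three processes may defeat it:
   - ionisation of the allyl ether by the Lewis acid with recombination at the primary allyl terminus, or weak enantiofacial discrimination in the copper stage;
   - Cope shift of the allyl unit from C1 to C5 before the palladium stage captures the dienone;
   - slow C-attack of the neutral enol ether on the π-allyl, or attack by a carbonyl oxygen with loss of the second methyl group.

   The fallback sets out from 7, makes the same two bonds stepwise with known chemistry and comes back to the route at 12. Ether 7 is rearranged with an achiral Lewis acid (Eu(fod)3, 10 mol %, CHCl3, 20–40 °C; Lewis-acid-catalysed aromatic Claisen rearrangement) to the racemic dienone F1. Both enol ethers are hydrolysed (2 M HCl, THF, 20 °C) to the racemic monocyclic triketone F2. Its dianion (Cs2CO3, 2.5 equiv) is closed by a conventional Tsuji–Trost alkylation (Pd(PPh3)4, 5 mol %, THF, 20 °C) to the racemic bicyclic triketone F3; C5 is the most basic carbon of the dianion, and O-allylation is reversible under zerovalent palladium. F3 is resolved by preparative chromatography on a chiral stationary phase to the (1R,5R)-enantiomer F4. F4 is taken through the hydroboration/Suzuki–Miyaura sequence of step 7 with 2.5 equiv of 9-BBN-H, the first equivalent being consumed by the acidic enol to give the bis-boron intermediate F5; acidic work-up then gives 12 directly.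

2. Step 7. What may go wrong: reduction of the cross-conjugated isobutyryl carbonyl group or of the C9 ketone by the borane, hydroboration of a prenyl group, or slow transmetalation and protodeboronation of the hindered β-branched alkylborane.

   The fallback sets out from 9 and comes back at 11 without any boron chemistry. Rhodium-catalysed hydroformylation (Rh(acac)(CO)2, 2 mol %, tris(2,4-di-tert-butylphenyl) phosphite, CO/H2 20 bar, toluene, 70 °C) should add the formyl group to the exocyclic carbon and hydrogen to C7 from the exo face, giving the endo aldehyde F6. Wittig olefination of F6 with isopropylidene(triphenyl)phosphorane (from i-PrPPh3I and n-BuLi, THF, −78 → 0 °C) should react only at the aldehyde and give 11.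

3. Step 4. What may go wrong: O-prenylation instead of C-prenylation, acid-induced cyclisation of the new prenyl group onto the neighbouring hydroxyl group, or further alkylation.

   The fallback sets out from 5 and comes back at 6. The phenol is O-alkylated at the tertiary terminus with tert-butyl 2-methylbut-3-en-2-yl carbonate (Pd(PPh3)4, 2 mol %, THF, 0 → 20 °C; Tsuji–Trost etherification under kinetic control) to the tertiary aryl ether F7. Heating F7 (toluene, 110 °C) should bring about an aromatic Claisen rearrangement to the only free ortho position; the allylic transposition turns the 1,1-dimethylallyl ether into the linear prenyl group, and tautomerisation gives 6.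

**Further compounds**

F1 | step 6 | rac-6-[3-(chloromethyl)-2-methylbut-3-en-2-yl]-3,5-dimethoxy-4-methyl-6-(3-methylbut-2-en-1-yl)-2-(2-methylpropanoyl)cyclohexa-2,4-dien-1-one | CC(C)C(=O)C1=C(OC)C(C)=C(OC)C(CC=C(C)C)(C(C)(C)C(=C)CCl)C1=O
F2 | step 6 | rac-6-[3-(chloromethyl)-2-methylbut-3-en-2-yl]-3,5-dihydroxy-4-methyl-6-(3-methylbut-2-en-1-yl)-2-(2-methylpropanoyl)cyclohexa-2,4-dien-1-one | CC(C)C(=O)C1=C(O)C(C)=C(O)C(CC=C(C)C)(C(C)(C)C(=C)CCl)C1=O
F3 | step 6 | rac-4-hydroxy-5,8,8-trimethyl-7-methylidene-1-(3-methylbut-2-en-1-yl)-3-(2-methylpropanoyl)bicyclo[3.3.1]non-3-ene-2,9-dione | C=C1CC2(C)C(=O)C(CC=C(C)C)(C(=O)C(C(=O)C(C)C)=C2O)C1(C)C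
F4 | step 6 | (1R,5R)-4-hydroxy-5,8,8-trimethyl-7-methylidene-1-(3-methylbut-2-en-1-yl)-3-(2-methylpropanoyl)bicyclo[3.3.1]non-3-ene-2,9-dione | C=C1C[C@@]2(C)C(=O)[C@](CC=C(C)C)(C(=O)C(C(=O)C(C)C)=C2O)C1(C)C
F5 | step 6 | (1R,5R,7R)-7-[(9-borabicyclo[3.3.1]nonan-9-yl)methyl]-4-[(9-borabicyclo[3.3.1]nonan-9-yl)oxy]-5,8,8-trimethyl-1-(3-methylbut-2-en-1-yl)-3-(2-methylpropanoyl)bicyclo[3.3.1]non-3-ene-2,9-dione | C(B1C2CCCC1CCC2)[C@@H]1C[C@@]2(C)C(=O)[C@](CC=C(C)C)(C(=O)C(C(=O)C(C)C)=C2OB3C4CCCC3CCC4)C1(C)C
F6 | step 7 | (1R,5R,7S)-4-methoxy-5,8,8-trimethyl-1-(3-methylbut-2-en-1-yl)-3-(2-methylpropanoyl)-7-(2-oxoethyl)bicyclo[3.3.1]non-3-ene-2,9-dione | O=CC[C@@H]1C[C@@]2(C)C(=O)[C@](CC=C(C)C)(C(=O)C(C(=O)C(C)C)=C2OC)C1(C)C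
F7 | step 4 | 1-{2,4-dimethoxy-3-methyl-6-[(2-methylbut-3-en-2-yl)oxy]phenyl}-2-methylpropan-1-one | CC(C)C(=O)c1c(OC(C)(C)C=C)cc(OC)c(C)c1OC
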